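**Retrosynthetic overview**

- Feature: ring B (C5–C10) holds an acyloin unit, the C9 carbonyl being bonded to C10, the fully substituted spiro carbon that carries the furan oxygen; ring B is fused to the gem-dimethylcyclopropane (C6, C7, C11) of (+)-3-carene.
- Late stage: MOM removal, oxidation of C8 (C9 ketone to the C8,C9-dione), chalcone formation at the aryl acetyl group and furan closure (aryl–O bond from the C10 alkoxide) lead back to a cis-fused C10 ketol.
- Key disconnection: C9–C10, formed by a carbene-catalysed crossed benzoin reaction of the C9 aldehyde with the C10 ketone of ring A, which closes ring B.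
- Ring A keto aldehyde: the C1–aryl bond comes from palladium coupling of a silyl enol ether with an aryl bromide. Ring A comes from a prochiral 2-cyclopropyl-2-methylcyclohexane-1,3-dione (carene keto acetal plus methyl acrylate), desymmetrised by CBS reduction (C5) and hydroxyl-directed hydrogenation (C4).
- Ring order: cyclopropane (chiral pool), then ring A, then ring B (key step), then the dihydrofuran; the two benzene rings are bought.

Key step: step 14

Assumption: terpenoid atoms are numbered C1–C11 (ring A = C1–C5 and C10; ring B = C5–C10; cyclopropane = C6, C7, C11; C1 carries the aryl group), and C1 of the 2-aryl ketones 18 and 19 is taken as configurationally labile, so they are drawn as the epimer that is carried on.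

**Route**

Step 1
Reactants: 1 (+)-3-carene
Product: 4 1-[(1S,3R)-3-(2,2-dimethoxyethyl)-2,2-dimethylcyclopropyl]propan-2-one (keto acetal), via methoxy hydroperoxide aldehyde 2 (not isolated), via methoxy hydroperoxide acetal 3 (not isolated)
Conditions: O3, CH2Cl2/MeOH, −78 °C; TsOH·H2O (cat.), −78 °C → rt; then NaHCO3, Me2S, rt
Reagents that add atoms: ozone, [O-][O+]=O; methanol, CO
Why: Ozonolysis with unsymmetrical work-up: in methanol the carbonyl oxide forms on the methyl-bearing alkene carbon and is trapped as the methoxy hydroperoxide, so acid acetalises only the free aldehyde (C9) before Me2S releases the methyl ketone; C6 and C7 are taken over unchanged from 1.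

Step 2
Reactants: 4 keto acetal; 5 methyl acrylate
Product: 7 2-[cis-3-(2,2-dimethoxyethyl)-2,2-dimethylcyclopropyl]cyclohexane-1,3-dione, via keto ester 6 (not isolated)
Conditions: LiN(i-Pr)2, THF, −78 °C; 5, −78 °C; then KOt-Bu, −78 °C → rt; aq. NaH2PO4 (pH 5)
Reagents that add atoms: none
Why: Kinetic deprotonation at the methyl group and Michael addition to the acrylate give the 5-oxo ester, and Dieckmann condensation of the C5 enolate onto the ester then closes ring A as the 2-substituted 1,3-dione, whose stable enolate drives the closure; no stereocentre is formed.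

Step 3
Reactants: 7 cyclopropyl dione
Product: 8 2-[cis-3-(2,2-dimethoxyethyl)-2,2-dimethylcyclopropyl]-2-methylcyclohexane-1,3-dione
Conditions: MeI, Cs2CO3, MeCN, rt
Reagents that add atoms: iodomethane, CI
Why: C-alkylation of the 1,3-dione enolate by the soft electrophile makes C5 quaternary but still prochiral, since its two carbonyl arms are constitutionally identical.

Step 4
Reactants: 8 methyl dione
Product: 9 (2R,3R)-2-[cis-3-(2,2-dimethoxyethyl)-2,2-dimethylcyclopropyl]-3-hydroxy-2-methylcyclohexan-1-one (hydroxyl cis to the cyclopropyl group)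
Conditions: (3aS)-1-methyl-3,3-diphenyltetrahydro-1H,3H-pyrrolo[1,2-c][1,3,2]oxazaborole (20 mol %), BH3·SMe2, THF, −30 °C; MeOH, then aqueous work-up
Reagents that add atoms: none
Why: Corey–Bakshi–Shibata reduction: the catalyst, expected to give the (R)-carbinol with the quaternary carbon as the large group, and the substrate, which takes hydride anti to the cyclopropyl group, agree for only one of the two diastereotopic carbonyls, so this one becomes C10 and C5 is fixed as in the target.

Step 5
Reactants: 9 hydroxy ketone
Product: 10 2-[cis-3-(2,2-dimethoxyethyl)-2,2-dimethylcyclopropyl]-2-methyl-3-methylidenecyclohexan-1-ol (ring centres of 9)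
Conditions: Cp2TiMe2 (3 equiv), toluene/THF, 65 °C
Reagents that add atoms: dimethyltitanocene, C[Ti](C)(C1C=CC=C1)C1C=CC=C1
Why: Petasis methylenation: the titanium methylidene formed on heating converts the hindered C4 ketone into the exocyclic alkene under non-basic conditions, which spares the β-hydroxy ketone a retro-aldol opening.

Step 6
Reactants: 10 methylidene alcohol
Product: 11 2-[cis-3-(2,2-dimethoxyethyl)-2,2-dimethylcyclopropyl]-2,3-dimethylcyclohexan-1-ol (C4 and C5 methyl groups cis, hydroxyl trans to both)
Conditions: [Ir(cod)(PCy3)(py)]PF6 (5 mol %), H2 (1 atm), CH2Cl2, rt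
Reagents that add atoms: none
Why: Hydroxyl-directed hydrogenation: the cationic iridium catalyst bound to the C10 hydroxyl delivers hydrogen to the alkene face cis to it, which leaves the new C4 methyl group cis to the C5 methyl group.

Step 7
Reactants: 11 dimethyl alcohol
Product: 12 2-[cis-3-(2,2-dimethoxyethyl)-2,2-dimethylcyclopropyl]-2,3-dimethylcyclohexan-1-one (ring A ketone, C4 and C5 methyl groups cis)
Conditions: 1,1,1-triacetoxy-1,1-dihydro-1,2-benziodoxol-3(1H)-one, pyridine, CH2Cl2, 0 °C → rt
Reagents that add atoms: none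
Why: Dess–Martin oxidation of the secondary C10 alcohol to the ketone under buffered conditions that leave the dimethyl acetal and the C4 and C5 centres untouched.

Step 8
Reactants: 12 ring A ketone
Product: 13 trimethylsilyl enol ether of 12 (C10–O–Si, C1=C10 double bond)
Conditions: LiN(i-Pr)2, THF, −78 °C; Me3SiCl, −78 → 0 °C
Reagents that add atoms: chlorotrimethylsilane, C[Si](C)(C)Cl
Why: C5 is quaternary, so enolisation can only occur towards C1 and silylation gives a single regioisomeric silyl enol ether.

Step 9
Reactants: 14 1-(2,6-difluoro-4-methoxyphenyl)ethan-1-one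
Product: 15 1-(2-fluoro-6-hydroxy-4-methoxyphenyl)ethan-1-one
Conditions: KOH (2.2 equiv), DMSO/H2O, 70 °C; then 1 M HCl
Reagents that add atoms: potassium hydroxide, [K+].[OH-]
Why: Nucleophilic aromatic substitution: hydroxide displaces one of the two equivalent fluorides ortho to the acetyl group, and the phenoxide formed deactivates the ring against a second substitution.

Step 10
Reactants: 15 fluoro phenol
Product: 16 1-[2-fluoro-4-methoxy-6-(methoxymethoxy)phenyl]ethan-1-one
Conditions: NaH, DMF, 0 °C; MeOCH2Cl, 0 °C → rt
Reagents that add atoms: chloromethyl methyl ether, COCCl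
Why: Williamson-type alkylation of the sodium phenoxide gives the base-stable MOM ether that masks the phenol through the palladium, carbene and strong-base steps.

Step 11
Reactants: 16 MOM ether
Product: 17 1-[3-bromo-2-fluoro-4-methoxy-6-(methoxymethoxy)phenyl]ethan-1-one
Conditions: N-bromosuccinimide, MeCN, 0 °C → rt
Reagents that add atoms: N-bromosuccinimide, BrN1C(=O)CCC1=O
Why: Electrophilic aromatic bromination takes the position para to the methoxymethoxy group and ortho to the methoxy group (between fluorine and methoxy), the other free position lying between two alkoxy groups, and the neutral conditions avoid bromination of the acetyl methyl group.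

Step 12
Reactants: 13 silyl enol ether; 17 aryl bromide
Product: 18 6-aryl-2-[cis-3-(2,2-dimethoxyethyl)-2,2-dimethylcyclopropyl]-2,3-dimethylcyclohexan-1-one, aryl = 3-acetyl-2-fluoro-6-methoxy-4-(methoxymethoxy)phenyl
Conditions: Pd(OAc)2 (5 mol %), P(t-Bu)3 (10 mol %), Bu3SnF, CsF, toluene, 85 °C
Reagents that add atoms: none
Why: Palladium-catalysed α-arylation of a silyl enol ether: fluoride turns 13 into a tin enolate (Bu3SnF is regenerated by CsF) that transmetalates to the aryl palladium bromide from 17, and reductive elimination forms the C1–aryl bond without a strong base, so the enolisable acetyl group of 17 is left alone.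

Step 13
Reactants: 18 aryl ketone acetal
Product: 19 2-{cis-3-[3-aryl-1,6-dimethyl-2-oxocyclohexyl]-2,2-dimethylcyclopropyl}acetaldehyde (ring A keto aldehyde, aryl as in 18)
Conditions: oxalic acid, THF/H2O, rt
Reagents that add atoms: water, O
Why: Acid-catalysed acetal hydrolysis: the dimethyl acetal of the aliphatic aldehyde is far more labile than the aryl MOM ether, so mild aqueous acid frees the C9 aldehyde alone.

Step 14
Reactants: 19 ring A keto aldehyde
Product: 20 cis-fused ketol (ring B closed; C9 ketone; C10 hydroxyl cis to the C5 methyl, the C4 methyl and the C1 aryl group; aryl fluoride intact)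
Conditions: 2-(pentafluorophenyl)-6,7-dihydro-5H-pyrrolo[2,1-c][1,2,4]triazol-2-ium tetrafluoroborate (20 mol %), DBU (15 mol %), toluene (0.02 M), 40 °C
Reagents that add atoms: none
Why: Deprotonation of the triazolium salt gives the carbene, which adds to the C9 aldehyde and after proton transfer forms the Breslow intermediate, whose nucleophilic C9 attacks the C10 ketone of ring A before the carbene is released from the alkoxide. This is the carbene-catalysed intramolecular crossed benzoin reaction of an aldehyde with a ketone, a known reaction type. Ring B closes in a 6-exo-trig mode through the new C9–C10 bond. The new stereocentre C10 is controlled by the tether: C9 hangs on C5 through the cis-cyclopropane (C6, C7), and delivery from an axial C6 branch along the equatorial trajectory should give the cis ring fusion, with the hydroxyl cis to the C5 methyl group, as in related aldol and benzoin closures onto α-quaternary cyclohexanones. C1, benzylic and α to the ketone, epimerises under the basic conditions and the addition is reversible, so the mixture should drain into the ketol with the aryl group equatorial and cis to the hydroxyl, the one needed for the furan closure. The step needs the acyl-anion addition to win over base-mediated aldol closure of the enolisable aldehyde (C8 onto C10) and over intermolecular benzoin coupling; less base than azolium salt, high dilution and the proximity of C9 to C10 should secure this.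

Step 15
Reactants: 20 ketol
Product: 21 tetracyclic aryl methyl ketone (cis-fused 2,3-dihydrobenzofuran closed between the C10 oxygen and the former fluoro carbon; C9 ketone, C8 methylene)
Conditions: NaH, DMF, 0 °C → rt
Reagents that add atoms: none
Why: Intramolecular nucleophilic aromatic substitution: the C10 alkoxide displaces the fluoride ortho to the acetyl group and closes the five-membered ring, which is possible only for the ketol with the aryl group cis to the oxygen, so C1 and C10 keep the configuration set in step 14.

Step 16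
Reactants: 21 tetracyclic aryl methyl ketone; 22 4-methoxybenzaldehyde
Product: 25 (E)-chalcone MOM ether with C9 ketone and C8 methylene, via aldol adduct 23 (not isolated), via mesylate 24 (not isolated)
Conditions: LiN(SiMe3)2 (1.1 equiv), THF, −78 °C; 22, −78 °C; then MeSO2Cl, Et3N, −78 °C → rt
Reagents that add atoms: none
Why: Directed aldol condensation: the amide base removes a proton from the unhindered, more acidic acetyl methyl group rather than from C8, the lithium enolate adds to the aldehyde, and mesylation followed by E1cB elimination gives the (E)-enone.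

Step 17
Reactants: 25 chalcone MOM ether
Product: 26 MOM ether of the target (C8,C9-dione)
Conditions: SeO2, 1,4-dioxane, 90 °C
Reagents that add atoms: selenium dioxide, O=[Se]=O
Why: Riley oxidation: C8 is the only enolisable position left (C10 is quaternary and the acetyl methyl group has been used up), so SeO2 converts the C8 methylene next to the C9 ketone into the 1,2-dione, while the MOM ether keeps the chalcone from oxidative cyclisation.

Step 18
Reactants: 26 MOM ether of the target
Product: 27 CNP0121765.1
Conditions: HCl (1.25 M in MeOH), 0 °C → rt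
Reagents that add atoms: none
Why: Acid-catalysed acetal exchange with methanol removes the MOM group under conditions mild enough for the cyclopropyl dione and the chalcone, and the freed phenol is held by a hydrogen bond to the enone carbonyl.

**Compound list**

1 | (+)-3-carene, (1S,6R)-3,7,7-trimethylbicyclo[4.1.0]hept-3-ene | CC1=CC[C@@H]2[C@H](C1)C2(C)C | starting material
2 | cis-2-[3-(2-hydroperoxy-2-methoxypropyl)-2,2-dimethylcyclopropyl]acetaldehyde (cyclopropane centres of 1; epimers at the hydroperoxy carbon) | COC(C)(OO)C[C@H]1[C@@H](CC=O)C1(C)C | intermediate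
3 | cis-1-(2,2-dimethoxyethyl)-3-(2-hydroperoxy-2-methoxypropyl)-2,2-dimethylcyclopropane (cyclopropane centres of 1; epimers at the hydroperoxy carbon) | COC(C)(OO)C[C@H]1[C@@H](CC(OC)OC)C1(C)C | intermediate
4 | 1-[(1S,3R)-3-(2,2-dimethoxyethyl)-2,2-dimethylcyclopropyl]propan-2-one | CC(=O)C[C@H]1[C@@H](CC(OC)OC)C1(C)C | intermediate
5 | methyl acrylate | C=CC(=O)OC | starting material
6 | methyl 6-[(1S,3R)-3-(2,2-dimethoxyethyl)-2,2-dimethylcyclopropyl]-5-oxohexanoate | COC(=O)CCCC(=O)C[C@H]1[C@@H](CC(OC)OC)C1(C)C | intermediate
7 | 2-[cis-3-(2,2-dimethoxyethyl)-2,2-dimethylcyclopropyl]cyclohexane-1,3-dione (cyclopropane centres of 4) | O=C1CCCC(=O)C1[C@H]2[C@@H](CC(OC)OC)C2(C)C | intermediate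
8 | 2-[cis-3-(2,2-dimethoxyethyl)-2,2-dimethylcyclopropyl]-2-methylcyclohexane-1,3-dione (cyclopropane centres of 4; C5 prochiral) | CC1(C(=O)CCCC1=O)[C@H]2[C@@H](CC(OC)OC)C2(C)C | intermediate
9 | (2R,3R)-2-[cis-3-(2,2-dimethoxyethyl)-2,2-dimethylcyclopropyl]-3-hydroxy-2-methylcyclohexan-1-one (hydroxyl cis to the cyclopropyl group) | O[C@@H]1CCCC(=O)[C@]1(C)[C@H]2[C@@H](CC(OC)OC)C2(C)C | intermediate
10 | 2-[cis-3-(2,2-dimethoxyethyl)-2,2-dimethylcyclopropyl]-2-methyl-3-methylidenecyclohexan-1-ol (ring centres of 9) | O[C@@H]1CCCC(=C)[C@]1(C)[C@H]2[C@@H](CC(OC)OC)C2(C)C | intermediate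
11 | 2-[cis-3-(2,2-dimethoxyethyl)-2,2-dimethylcyclopropyl]-2,3-dimethylcyclohexan-1-ol (methyl groups cis; hydroxyl trans to both) | O[C@@H]1CCC[C@@H](C)[C@]1(C)[C@H]2[C@@H](CC(OC)OC)C2(C)C | intermediate
12 | 2-[cis-3-(2,2-dimethoxyethyl)-2,2-dimethylcyclopropyl]-2,3-dimethylcyclohexan-1-one (C4 and C5 methyl groups cis, as in the target) | O=C1CCC[C@@H](C)[C@]1(C)[C@H]2[C@@H](CC(OC)OC)C2(C)C | intermediate
13 | trimethylsilyl enol ether of 12 (C1=C10) | C[Si](C)(C)OC1=CCC[C@@H](C)[C@]1(C)[C@H]2[C@@H](CC(OC)OC)C2(C)C | intermediate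
14 | 1-(2,6-difluoro-4-methoxyphenyl)ethan-1-one | CC(=O)c1c(F)cc(OC)cc1F | starting material
15 | 1-(2-fluoro-6-hydroxy-4-methoxyphenyl)ethan-1-one | CC(=O)c1c(O)cc(OC)cc1F | intermediate
16 | 1-[2-fluoro-4-methoxy-6-(methoxymethoxy)phenyl]ethan-1-one | CC(=O)c1c(OCOC)cc(OC)cc1F | intermediate
17 | 1-[3-bromo-2-fluoro-4-methoxy-6-(methoxymethoxy)phenyl]ethan-1-one | CC(=O)c1c(OCOC)cc(OC)c(Br)c1F | intermediate
18 | 6-[3-acetyl-2-fluoro-6-methoxy-4-(methoxymethoxy)phenyl]-2-[cis-3-(2,2-dimethoxyethyl)-2,2-dimethylcyclopropyl]-2,3-dimethylcyclohexan-1-one (C4, C5 as in 12; C1 labile, drawn with the aryl group trans to the cyclopropyl group) | CC(=O)c1c(OCOC)cc(OC)c(c1F)[C@H]2CC[C@@H](C)[C@](C)([C@H]3[C@@H](CC(OC)OC)C3(C)C)C2=O | intermediate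
19 | 2-{cis-3-[3-aryl-1,6-dimethyl-2-oxocyclohexyl]-2,2-dimethylcyclopropyl}acetaldehyde, aryl = 3-acetyl-2-fluoro-6-methoxy-4-(methoxymethoxy)phenyl (ring A keto aldehyde; centres as in 18) | CC(=O)c1c(OCOC)cc(OC)c(c1F)[C@H]2CC[C@@H](C)[C@](C)([C@H]3[C@@H](CC=O)C3(C)C)C2=O | intermediate
20 | cis-fused ketol: ring A, ring B and cyclopropane, C9 ketone, C10 hydroxyl cis to the C5 methyl, the C4 methyl and the C1 aryl group (aryl as in 19) | CC(=O)c1c(OCOC)cc(OC)c(c1F)[C@H]2CC[C@@H](C)[C@]3(C)[C@H]4[C@H](C4(C)C)CC(=O)[C@]23O | intermediate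
21 | tetracyclic aryl methyl ketone: cis-fused dihydrobenzofuran on C1/C10, C9 ketone, C8 methylene, acetyl ortho to the furan oxygen, MOM ether | CC(=O)c1c(OCOC)cc(OC)c2c1O[C@]13C(=O)C[C@@H]4[C@@H](C4(C)C)[C@@]1(C)[C@H](C)CC[C@H]23 | intermediate
22 | 4-methoxybenzaldehyde | COc1ccc(C=O)cc1 | starting material
23 | aldol adduct of 21 and 22 (β-hydroxy ketone, formed as its lithium alkoxide; epimers at the carbinol carbon) | COc1ccc(C(O)CC(=O)c2c(OCOC)cc(OC)c3c2O[C@]24C(=O)C[C@@H]5[C@@H](C5(C)C)[C@@]2(C)[C@H](C)CC[C@H]34)cc1 | intermediate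
24 | methanesulfonate of 23 | COc1ccc(C(OS(C)(=O)=O)CC(=O)c2c(OCOC)cc(OC)c3c2O[C@]24C(=O)C[C@@H]5[C@@H](C5(C)C)[C@@]2(C)[C@H](C)CC[C@H]34)cc1 | intermediate
25 | (E)-chalcone MOM ether with C9 ketone and C8 methylene | COc1ccc(/C=C/C(=O)c2c(OCOC)cc(OC)c3c2O[C@]24C(=O)C[C@@H]5[C@@H](C5(C)C)[C@@]2(C)[C@H](C)CC[C@H]34)cc1 | intermediate
26 | MOM ether of the target (C8,C9-dione) | COc1ccc(/C=C/C(=O)c2c(OCOC)cc(OC)c3c2O[C@]24C(=O)C(=O)[C@@H]5[C@@H](C5(C)C)[C@@]2(C)[C@H](C)CC[C@H]34)cc1 | intermediate
27 | CNP0121765.1 | COc1ccc(/C=C/C(=O)c2c(O)cc(OC)c3c2O[C@]24C(=O)C(=O)[C@@H]5[C@@H](C5(C)C)[C@@]2(C)[C@H](C)CC[C@H]34)cc1 | target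

**Step count and risks**

Total step count: 18. Longest linear sequence: 15 steps (steps 1–8 and 12–18, from 1).

Steps most likely to fail:

Step 14 (key step). The hindered C10 ketone, flanked by the quaternary C5 and the aryl-bearing C1, may accept the bulky Breslow intermediate too slowly. Base-mediated aldol closure of the aldehyde enolate (C8 onto C10) or intermolecular benzoin coupling would then take over, and the C1 epimers may not converge. The fallback makes the same C9–C10 bond by a nitroaldol closure and sets out from 19. The aldehyde is reduced selectively (NaBH4, EtOH, −78 °C) to the primary alcohol F1, which is converted (I2, PPh3, imidazole) into the iodide F2 and then by Kornblum substitution (NaNO2, DMF) into the nitro compound F3, in which C9 is the most acidic carbon. DBU then closes ring B by intramolecular Henry addition of the C9 nitronate to the C10 ketone, giving the nitro alcohol F4. A Nef reaction (NaOMe, then buffered aqueous TiCl3) turns the C9 nitro group into the ketone, and the route is rejoined at 20.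

Step 12. Transmetalation and reductive elimination at the aryl palladium species with two ortho substituents may be slow, so that protodesilylation of the enol ether or β-hydride elimination to the enone competes. The fallback sets out from 13 and 17. Saegusa–Ito oxidation of 13 (Pd(OAc)2, MeCN) gives the enone F5, and iodination (I2, pyridine, CH2Cl2) gives the α-iodo enone F6. Miyaura borylation of 17 (B2pin2, Pd(dppf)Cl2, KOAc, dioxane) gives the pinacol boronate F7. Suzuki–Miyaura coupling of F6 with F7 (Pd(PPh3)4, K3PO4, dioxane) gives the 2-aryl enone F8, and hydrogenation of its C1=C2 bond (H2, palladium on carbon, EtOAc) rejoins the route at 18.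

Step 4. The catalyst may discriminate poorly between the two diastereotopic carbonyl groups if the chiral cyclopropyl group opposes it, and over-reduction to the diol may occur. The fallback gives up reagent control for separation with recycling and sets out from 8. NaBH4 (one hydride equivalent, MeOH/CH2Cl2, −78 °C) should still attack anti to the cyclopropyl group but reduce either carbonyl, giving 9 together with the diastereomeric hydroxy ketone F9. The two are separated by chromatography, F9 is oxidised back to 8 (Dess–Martin oxidation) and recycled, and the route is rejoined at 9.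

**Further compounds**

F1 | step 14 | 6-aryl-2-[cis-3-(2-hydroxyethyl)-2,2-dimethylcyclopropyl]-2,3-dimethylcyclohexan-1-one (aryl and centres as in 19) | CC(=O)c1c(OCOC)cc(OC)c(c1F)[C@H]2CC[C@@H](C)[C@](C)([C@H]3[C@@H](CCO)C3(C)C)C2=O
F2 | step 14 | 6-aryl-2-[cis-3-(2-iodoethyl)-2,2-dimethylcyclopropyl]-2,3-dimethylcyclohexan-1-one | CC(=O)c1c(OCOC)cc(OC)c(c1F)[C@H]2CC[C@@H](C)[C@](C)([C@H]3[C@@H](CCI)C3(C)C)C2=O
F3 | step 14 | 6-aryl-2-[cis-2,2-dimethyl-3-(2-nitroethyl)cyclopropyl]-2,3-dimethylcyclohexan-1-one | CC(=O)c1c(OCOC)cc(OC)c(c1F)[C@H]2CC[C@@H](C)[C@](C)([C@H]3[C@@H](CC[N+](=O)[O-])C3(C)C)C2=O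
F4 | step 14 | nitro alcohol: analogue of 20 with a nitro group at C9 in place of the ketone (C9 epimers) | CC(=O)c1c(OCOC)cc(OC)c(c1F)[C@H]2CC[C@@H](C)[C@]3(C)[C@H]4[C@H](C4(C)C)CC([N+](=O)[O-])[C@]23O
F5 | step 12 | 6-[cis-3-(2,2-dimethoxyethyl)-2,2-dimethylcyclopropyl]-5,6-dimethylcyclohex-2-en-1-one (centres of 12) | O=C1C=CC[C@@H](C)[C@]1(C)[C@H]2[C@@H](CC(OC)OC)C2(C)C
F6 | step 12 | 6-[cis-3-(2,2-dimethoxyethyl)-2,2-dimethylcyclopropyl]-2-iodo-5,6-dimethylcyclohex-2-en-1-one | O=C1C(I)=CC[C@@H](C)[C@]1(C)[C@H]2[C@@H](CC(OC)OC)C2(C)C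
F7 | step 12 | 1-[2-fluoro-4-methoxy-6-(methoxymethoxy)-3-(4,4,5,5-tetramethyl-1,3,2-dioxaborolan-2-yl)phenyl]ethan-1-one | CC(=O)c1c(OCOC)cc(OC)c(B2OC(C)(C)C(C)(C)O2)c1F
F8 | step 12 | 2-aryl-6-[cis-3-(2,2-dimethoxyethyl)-2,2-dimethylcyclopropyl]-5,6-dimethylcyclohex-2-en-1-one (aryl as in 18) | CC(=O)c1c(OCOC)cc(OC)c(c1F)C2=CC[C@@H](C)[C@](C)([C@H]3[C@@H](CC(OC)OC)C3(C)C)C2=O
F9 | step 4 | (2S,3S)-2-[cis-3-(2,2-dimethoxyethyl)-2,2-dimethylcyclopropyl]-3-hydroxy-2-methylcyclohexan-1-one (other carbonyl reduced; cyclopropane unchanged) | O[C@H]1CCCC(=O)[C@@]1(C)[C@H]2[C@@H](CC(OC)OC)C2(C)C
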